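The route rests on cutting the bond between the benzylic CH2 and C1 of the 3,4,5-trimethoxyphenyl ring. The key step exploits the hidden symmetry of the propane chain. Its CH2OH carbon and its benzylic CH2 are two like arms on the aryloxy-bearing methine, i.e. C2 and C4 of an oxetane whose ring oxygen is the hydroxyl oxygen. The precursor is therefore achiral 3-(4-allyl-2,6-dimethoxyphenoxy)oxetane. In one flask a chiral squaramide/TMSBr pair opens one enantiotopic C–O bond. The primary bromide so formed is then arylated by 3,4,5-trimethoxyphenylmagnesium bromide under copper catalysis. This operation sets the only stereocentre, joins both aryl fragments and unveils the alcohol.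

Key step: step 2

Assumption: the sense of induction of the squaramide cannot be read from the structures, so the catalyst antipode that gives (S)-5 is fixed in a pilot run (both antipodes are made in the same way), and 4 is taken as its commercial 0.5 M THF solution.

Step 1
Reactants: 1 4-allyl-2,6-dimethoxyphenol (methoxyeugenol); 2 oxetan-3-yl 4-methylbenzenesulfonate
Product: 3 3-(4-allyl-2,6-dimethoxyphenoxy)oxetane
Conditions: Cs2CO3 (1.5 equiv), DMF, 90 °C
Reagents that add atoms: none
Why: Williamson ether synthesis, an SN2 displacement of the oxetan-3-yl sulfonate by the caesium phenoxide and the standard entry to 3-aryloxyoxetanes; carbonate is too weak a base to move the allyl double bond into conjugation, and no stereocentre arises because 3 has a mirror plane.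

Step 2
Reactants: 3 3-(4-allyl-2,6-dimethoxyphenoxy)oxetane; 4 3,4,5-trimethoxyphenylmagnesium bromide (0.5 M in THF)
Product: 7 (2R)-2-(4-allyl-2,6-dimethoxyphenoxy)-3-(3,4,5-trimethoxyphenyl)propan-1-ol, via (S)-bromo silyl ether 5 (not isolated), via O-TMS ether of the target 6 (not isolated)
Conditions: (i) chiral arylpyrrolidine-derived squaramide H-bond-donor catalyst (5 mol %), TMSBr (1.1 equiv), Et2O, −80 °C, to full conversion of 3; (ii) 4 (2 equiv), Li2CuCl4 (5 mol %), NMP (4 equiv), THF, −30 °C to rt; (iii) 1 M aq. citric acid, MeOH, rt
Reagents that add atoms: bromotrimethylsilane, C[Si](C)(C)Br (its Si and Br atoms stand only in 5 and 6; none remains in 7)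
Why: The squaramide abstracts and holds the bromide of TMSBr, the silylated oxetanium ion of 3 pairs with this chiral anion complex, and bromide is delivered by SN2 to one of the two enantiotopic ring CH2 groups, release of ring strain making the opening irreversible and giving (S)-5 (closest known type: enantioselective desymmetrisation of 3-substituted, including 3-oxygenated, oxetanes with TMSBr under anion-binding hydrogen-bond-donor catalysis). The arylcuprate formed from 4 and catalytic Li2CuCl4 then displaces the primary bromide by SN2-type oxidative addition and reductive elimination from copper(III), which forms the CH2–aryl bond (closest known type: copper-catalysed Kumada-type coupling of aryl Grignard reagents with primary alkyl bromides). No ring is closed; the only ring event is the opening of the four-membered ring. The single new stereocentre is the former C3 of the oxetane, at which no bond is made or broken: its configuration is decided only by which CH2 group the catalyst lets bromide attack, and it passes unchanged through the substitution next to it, (S)-5 and (R)-7 having the same spatial arrangement and differing only in CIP ranking. The step needs group selectivity (secured by the mirror symmetry of 3 with one large C3 substituent for the catalyst to read, by the very low temperature that suppresses uncatalysed opening, and by complete consumption of 3 before 4 is added) and substitution in preference to loss of the β-aryloxy group, which is why a two-electron copper pathway is used: a β-aryloxyalkyl radical or a β-aryloxyalkyl-zinc, -nickel or -palladium species would be prone to expel the stabilised 2,6-dimethoxyphenoxyl radical or phenoxide. The O-TMS group installed by the opening shields the alcohol from 4 and is hydrolysed in the acidic work-up, and the allyl group and the five aryl methyl ethers should be inert to TMSBr at −80 °C and to the Grignard reagent.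

Compound list
1 | 4-allyl-2,6-dimethoxyphenol | C=CCc1cc(OC)c(O)c(OC)c1 | starting material
2 | oxetan-3-yl 4-methylbenzenesulfonate | Cc1ccc(cc1)S(=O)(=O)OC1COC1 | starting material
3 | 3-(4-allyl-2,6-dimethoxyphenoxy)oxetane (achiral) | C=CCc1cc(OC)c(OC2COC2)c(OC)c1 | intermediate
4 | 3,4,5-trimethoxyphenylmagnesium bromide | COc1cc([Mg]Br)cc(OC)c1OC | starting material
5 | [(2S)-3-bromo-2-(4-allyl-2,6-dimethoxyphenoxy)propoxy]trimethylsilane | C=CCc1cc(OC)c(O[C@@H](CO[Si](C)(C)C)CBr)c(OC)c1 | intermediate
6 | [(2R)-2-(4-allyl-2,6-dimethoxyphenoxy)-3-(3,4,5-trimethoxyphenyl)propoxy]trimethylsilane | C=CCc1cc(OC)c(O[C@@H](CO[Si](C)(C)C)Cc2cc(OC)c(OC)c(OC)c2)c(OC)c1 | intermediate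
7 | (2R)-2-(4-allyl-2,6-dimethoxyphenoxy)-3-(3,4,5-trimethoxyphenyl)propan-1-ol | C=CCc1cc(OC)c(O[C@@H](CO)Cc2cc(OC)c(OC)c(OC)c2)c(OC)c1 | target

Total step count: 2. Step 2 runs ring opening, coupling and desilylation in one flask.
Longest linear sequence: 2.

Steps most likely to fail (the route has only two steps, so both are ranked and there is no third entry):

1. Step 2.
- The two enantiotopic CH2 groups may be discriminated incompletely. Uncatalysed opening may compete. The ortho-methoxy oxygens may disturb the ion pair, or take part in a 6-exo opening followed by demethylation.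
- Substitution at the β-branched, β-oxygenated bromide may be slow enough for E2 loss of HBr to compete.
- The fallback sets out from 3 and 4 and comes back at 7. The oxetane ring of 3 is opened directly by 4 under copper(I) catalysis (CuI 10 mol %, THF, 50 °C). This is the classical copper-catalysed Grignard opening of oxetanes. The leaving oxygen stays tethered, so there is neither a halide intermediate nor an elimination pathway.
- The product is racemic 2-(4-allyl-2,6-dimethoxyphenoxy)-3-(3,4,5-trimethoxyphenyl)propan-1-ol F1.
- A lipase-catalysed kinetic resolution with vinyl acetate follows (enzyme chosen by screening for acylation of the (S)-alcohol, diisopropyl ether, rt, run slightly beyond half conversion). It should convert the unwanted enantiomer into (2S)-2-(4-allyl-2,6-dimethoxyphenoxy)-3-(3,4,5-trimethoxyphenyl)propyl acetate F2, which is separated by chromatography from the unreacted alcohol 7.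

2. Step 1.
- SN2 at the strained secondary carbon of 2 by the doubly ortho-substituted phenoxide may be sluggish. Prolonged heating with base may then shift the allyl double bond into conjugation or degrade the sulfonate.
- The fallback sets out from 1 and comes back at 3. It forms the aryl ether bond first and closes the four-membered ring afterwards.
- O-alkylation of 1 with diethyl bromomalonate (K2CO3, acetone, reflux; an activated electrophile) should give diethyl 2-(4-allyl-2,6-dimethoxyphenoxy)malonate F3.
- Reduction with LiAlH4 (THF, 0 °C) gives 2-(4-allyl-2,6-dimethoxyphenoxy)propane-1,3-diol F4.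
- One-pot monosulfonylation and 4-exo-tet Williamson closure follows (n-BuLi 1 equiv, TsCl 1 equiv, then n-BuLi 1 equiv, THF, 0 to 60 °C). It passes through racemic 2-(4-allyl-2,6-dimethoxyphenoxy)-3-hydroxypropyl 4-methylbenzenesulfonate F5 and delivers 3.

Further compounds
F1 | step 2 | racemic 2-(4-allyl-2,6-dimethoxyphenoxy)-3-(3,4,5-trimethoxyphenyl)propan-1-ol | C=CCc1cc(OC)c(OC(CO)Cc2cc(OC)c(OC)c(OC)c2)c(OC)c1
F2 | step 2 | (2S)-2-(4-allyl-2,6-dimethoxyphenoxy)-3-(3,4,5-trimethoxyphenyl)propyl acetate | C=CCc1cc(OC)c(O[C@H](COC(C)=O)Cc2cc(OC)c(OC)c(OC)c2)c(OC)c1
F3 | step 1 | diethyl 2-(4-allyl-2,6-dimethoxyphenoxy)malonate | C=CCc1cc(OC)c(OC(C(=O)OCC)C(=O)OCC)c(OC)c1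
F4 | step 1 | 2-(4-allyl-2,6-dimethoxyphenoxy)propane-1,3-diol | C=CCc1cc(OC)c(OC(CO)CO)c(OC)c1
F5 | step 1 | racemic 2-(4-allyl-2,6-dimethoxyphenoxy)-3-hydroxypropyl 4-methylbenzenesulfonate | C=CCc1cc(OC)c(OC(CO)COS(=O)(=O)c2ccc(C)cc2)c(OC)c1
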